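**Strategy.** In ring A the depside carbonyl sits on C1, between the C2 oxygen and C6, which bears the CH2–C(=O) arm. A 3-oxygenated aryne acquires exactly this vicinal acyl/alkyl pair beside an oxygen when it enters a malonyl C–C bond. The C1–C(=O) and C6–CH2 bonds are therefore cut together. In the forward sense, fluoride frees 3,5-bis(benzyloxy)benzyne from its silyl triflate. The aryne inserts into the CH2–C(=O)OAr bond of a malonic ester amide whose aryl ester oxygen already belongs to complete ring B and whose other end is a Weinreb amide. One operation gives the hindered depside link and the C6 arm. Heptyl Grignard addition and two deprotections finish the synthesis.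

Key step: step 8

Remark: the target has no stereocentre and no configured double bond, so no stereocontrol is needed. Ring A is numbered C1 (ester carbon), C2 and C4 (oxygens), C6 (oxononyl arm). Ring B is numbered C1' (acid), C2' (OMe), C4' (depside oxygen), C6' (heptyl). LiN(iPr)2, n-BuLi and C7H15MgBr are taken as commercial solutions.

**Step 1**
Reactants: 1 3,5-bis(benzyloxy)phenol
Product: 2 3,5-bis(benzyloxy)-2-bromophenol
Conditions: NBS (1.0 equiv), CH2Cl2, −78 °C to rt
Reagents that add atoms: N-bromosuccinimide, O=C1CCC(=O)N1Br
Why: Electrophilic aromatic bromination: the free hydroxyl is the strongest activator, and the two equivalent positions ortho to it (each also para to a benzyloxy group) are less crowded than C4 between two benzyloxy groups, so one equivalent of NBS at low temperature should give mainly the 2-bromide.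

**Step 2**
Reactants: 2 3,5-bis(benzyloxy)-2-bromophenol
Product: 5 3,5-bis(benzyloxy)-2-(trimethylsilyl)phenyl trifluoromethanesulfonate, via silyl ether 3 (not isolated), via lithium phenoxide 4 (not isolated)
Conditions: HMDS, THF, 65 °C, evaporate; then n-BuLi (1.1 equiv), THF, −78 °C; then Tf2O (1.2 equiv), −78 to 0 °C
Reagents that add atoms: hexamethyldisilazane, C[Si](C)(C)N[Si](C)(C)C; trifluoromethanesulfonic anhydride, O=S(=O)(OS(=O)(=O)C(F)(F)F)C(F)(F)F
Why: O-silylation, bromine–lithium exchange and a retro-Brook 1,3-shift of silicon from oxygen to the lithiated carbon give phenoxide 4, which Tf2O traps; this is the standard sequence to o-silylaryl triflates, and exchange at −78 °C is much faster than attack of n-BuLi on the benzyl ethers.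

**Step 3**
Reactants: 6 2-methoxy-6-methylbenzoic acid; 7 1-bromohexane
Product: 9 2-heptyl-6-methoxybenzoic acid, via dilithio dianion 8 (not isolated)
Conditions: LiN(iPr)2 (2.2 equiv), THF, −78 to 0 °C; then 7 (1.1 equiv), −78 °C to rt; 1 M HCl work-up
Reagents that add atoms: none
Why: Lateral lithiation of an o-toluic acid followed by SN2 alkylation: the carboxylate-stabilised benzylic dianion reacts at carbon with the primary bromide (CH2 plus hexyl gives heptyl), and an amide base is chosen because an alkyllithium could displace the methoxy group ortho to the carboxylate.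

**Step 4**
Reactants: 9 2-heptyl-6-methoxybenzoic acid
Product: 10 tert-butyl 2-heptyl-6-methoxybenzoate
Conditions: tert-butyl 2,2,2-trichloroacetimidate (2 equiv), BF3·OEt2 (cat.), CH2Cl2/cyclohexane, rt
Reagents that add atoms: tert-butyl 2,2,2-trichloroacetimidate, CC(C)(C)OC(=N)C(Cl)(Cl)Cl
Why: Alkylative esterification with a trichloroacetimidate: the carboxyl oxygen captures the tert-butyl cation, so nothing has to attack the carbonyl carbon shielded by its two ortho substituents.

**Step 5**
Reactants: 10 tert-butyl 2-heptyl-6-methoxybenzoate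
Product: 12 tert-butyl 2-heptyl-4-hydroxy-6-methoxybenzoate, via pinacol boronate 11 (not isolated)
Conditions: [Ir(OMe)(cod)]2 (1.5 mol %), 4,4'-di-tert-butyl-2,2'-bipyridine (3 mol %), B2pin2 (1.0 equiv), THF, 80 °C; then 30% aq H2O2, 2 M NaOH, THF, 0 °C to rt; mild acid work-up
Reagents that add atoms: bis(pinacolato)diboron, CC1(C)OB(OC1(C)C)B1OC(C)(C)C(C)(C)O1 (boryl group of 11); hydrogen peroxide, OO (phenol oxygen of 12)
Why: One-pot iridium-catalysed C–H borylation and boronate oxidation: the borylation is sterically controlled, and in this 1,2,3-trisubstituted ring only C4'–H has hydrogen on both sides; the tert-butyl ester offers no arene C–H of its own and is too hindered to be saponified during the oxidation.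

**Step 6**
Reactants: 13 2,2-dimethyl-1,3-dioxane-4,6-dione (Meldrum's acid)
Product: 14 3-[methoxy(methyl)amino]-3-oxopropanoic acid (N-methoxy-N-methylmalonamic acid)
Conditions: MeNHOMe·HCl (1.05 equiv), Et3N (1.05 equiv), MeCN, sealed tube, 75 °C
Reagents that add atoms: N,O-dimethylhydroxylamine hydrochloride, CNOC.Cl
Why: Aminolysis of Meldrum's acid: the amine, about as weakly basic as an aniline, attacks one ring carbonyl and the opened hemiketal loses acetone to leave the malonic half-amide, at a temperature kept below that of decarboxylation.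

**Step 7**
Reactants: 12 tert-butyl 2-heptyl-4-hydroxy-6-methoxybenzoate; 14 N-methoxy-N-methylmalonamic acid
Product: 15 tert-butyl 2-heptyl-6-methoxy-4-({3-[methoxy(methyl)amino]-3-oxopropanoyl}oxy)benzoate (ring B aryl malonamate)
Conditions: DCC (1.1 equiv), DMAP (5 mol %), CH2Cl2, 0 °C to rt; filtration, non-basic work-up
Reagents that add atoms: none
Why: Steglich esterification: the O-acylisourea of the malonic half-amide (or the acylketene derived from it) is captured by the C4' phenol, which is unhindered because both of its neighbours carry hydrogen.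

**Step 8**
Reactants: 5 3,5-bis(benzyloxy)-2-(trimethylsilyl)phenyl trifluoromethanesulfonate; 15 ring B aryl malonamate
Product: 18 tert-butyl 4-{[2,4-bis(benzyloxy)-6-{2-[methoxy(methyl)amino]-2-oxoethyl}benzoyl]oxy}-2-heptyl-6-methoxybenzoate, via aryne 16 (not isolated), via benzocyclobutenoxide 17 (not isolated)
Conditions: dry CsF (3 equiv), MeCN, 25–40 °C, 5 (1.3 equiv) added slowly by syringe pump to 15
Reagents that add atoms: none
Why: Proposed new method: fluoride removes the silyl group of 5 and triflate departs to give aryne 16, while fluoride at the start and the product enolate thereafter deprotonate the doubly activated CH2 of 15. The carbanion attacks the aryne carbon remote from the neighbouring benzyloxy group (future C6), since that inductively withdrawing oxygen distorts the triple bond and stabilises the charge arising on the adjacent carbon (future C1); the C4 benzyloxy group is too far away to override this. The C1 aryl anion closes a transient four-membered ring 4-exo-trig on the aryl ester carbonyl, which is more electrophilic than the nitrogen-stabilised amide carbonyl, and alkoxide 17 sheds its strain by cleaving the old malonyl C–C bond to a benzylic amide enolate that is protonated by fresh 15, so that 18 keeps no new ring and no stereocentre (the two centres of 17 vanish). The closest known reaction type is the fluoride-induced acyl-alkylation of arynes by dialkyl malonates and beta-keto esters; a malonyl unit that pairs an aryl ester with an amide has not been used. Three selectivities are needed: site of attack on 16 (C2 benzyloxy group), choice of carbonyl (aryl ester over Weinreb amide) and C–C over C–O cleavage in 17, where any expelled ring B phenoxide can re-add to the strained benzocyclobutenone and still end in 18. Ambient temperature, dry CsF and slow addition of 5 keep the aryne dilute, so that phenoxide lost by E1cB ketene formation from the enolate of 15 recombines before it is arylated.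

**Step 9**
Reactants: 18 Weinreb amide depside; 19 heptylmagnesium bromide
Product: 21 tert-butyl 4-{[2,4-bis(benzyloxy)-6-(2-oxononyl)benzoyl]oxy}-2-heptyl-6-methoxybenzoate, via magnesium chelate 20 (not isolated)
Conditions: C7H15MgBr (1.4 equiv), THF, −40 to −10 °C; inverse quench into cold 0.5 M HCl
Reagents that add atoms: none
Why: Weinreb ketone synthesis: the five-membered magnesium chelate 20 holds the tetrahedral adduct until the acidic quench, so no second addition occurs and the ketone never meets base, while the depside carbonyl (two ortho substituents on ring A) and the tert-butyl ester (two ortho substituents on ring B) are sterically shielded from the Grignard reagent.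

**Step 10**
Reactants: 21 keto depside tert-butyl ester
Product: 22 4-{[2,4-bis(benzyloxy)-6-(2-oxononyl)benzoyl]oxy}-2-heptyl-6-methoxybenzoic acid
Conditions: TFA/CH2Cl2 (1:4), 0 °C to rt
Reagents that add atoms: none
Why: Acidolysis of a tert-butyl ester by alkyl–oxygen cleavage with loss of isobutene; the aryl benzyl ethers, methyl ether, ketone and hindered depside ester should tolerate a short exposure to dilute TFA, and keeping the phenols benzylated makes ring A less prone to tert-butylation.

**Step 11**
Reactants: 22 dibenzyl depside acid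
Product: 23 4-{[2,4-dihydroxy-6-(2-oxononyl)benzoyl]oxy}-2-heptyl-6-methoxybenzoic acid (target CNP0406321.0)
Conditions: H2 (1 atm), 10% Pd/C, EtOAc, rt; filtration, evaporation
Reagents that add atoms: none
Why: Catalytic hydrogenolysis of the two aryl benzyl ethers under neutral conditions; the ketone is not conjugated with the ring, and it, the depside ester, the acid and the methyl ether are inert at one atmosphere.

**Compound list**
1 | 3,5-bis(benzyloxy)phenol | Oc1cc(OCc2ccccc2)cc(OCc2ccccc2)c1 | starting material
2 | 3,5-bis(benzyloxy)-2-bromophenol | Oc1cc(OCc2ccccc2)cc(OCc2ccccc2)c1Br | intermediate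
3 | [3,5-bis(benzyloxy)-2-bromophenoxy]trimethylsilane | C[Si](C)(C)Oc1cc(OCc2ccccc2)cc(OCc2ccccc2)c1Br | intermediate (not isolated)
4 | lithium 3,5-bis(benzyloxy)-2-(trimethylsilyl)phenoxide | [Li+].[O-]c1cc(OCc2ccccc2)cc(OCc2ccccc2)c1[Si](C)(C)C | intermediate (not isolated)
5 | 3,5-bis(benzyloxy)-2-(trimethylsilyl)phenyl trifluoromethanesulfonate | C[Si](C)(C)c1c(OCc2ccccc2)cc(OCc2ccccc2)cc1OS(=O)(=O)C(F)(F)F | intermediate
6 | 2-methoxy-6-methylbenzoic acid | COc1cccc(C)c1C(=O)O | starting material
7 | 1-bromohexane | CCCCCCBr | starting material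
8 | dilithium salt of the carboxylate/benzylic dianion of 6 | [Li+].[Li+].[CH2-]c1cccc(OC)c1C(=O)[O-] | intermediate (not isolated)
9 | 2-heptyl-6-methoxybenzoic acid | CCCCCCCc1cccc(OC)c1C(=O)O | intermediate
10 | tert-butyl 2-heptyl-6-methoxybenzoate | CCCCCCCc1cccc(OC)c1C(=O)OC(C)(C)C | intermediate
11 | tert-butyl 2-heptyl-6-methoxy-4-(4,4,5,5-tetramethyl-1,3,2-dioxaborolan-2-yl)benzoate | CCCCCCCc1cc(B2OC(C)(C)C(C)(C)O2)cc(OC)c1C(=O)OC(C)(C)C | intermediate (not isolated)
12 | tert-butyl 2-heptyl-4-hydroxy-6-methoxybenzoate | CCCCCCCc1cc(O)cc(OC)c1C(=O)OC(C)(C)C | intermediate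
13 | 2,2-dimethyl-1,3-dioxane-4,6-dione | CC1(C)OC(=O)CC(=O)O1 | starting material
14 | 3-[methoxy(methyl)amino]-3-oxopropanoic acid | CON(C)C(=O)CC(=O)O | intermediate
15 | tert-butyl 2-heptyl-6-methoxy-4-({3-[methoxy(methyl)amino]-3-oxopropanoyl}oxy)benzoate | CON(C)C(=O)CC(=O)Oc1cc(CCCCCCC)c(C(=O)OC(C)(C)C)c(OC)c1 | intermediate
16 | 3,5-bis(benzyloxy)benzyne | C1#CC(OCc2ccccc2)=CC(OCc2ccccc2)=C1 | intermediate (not isolated)
17 | cesium benzocyclobutenoxide from ring closure on the aryl ester carbonyl (transient, configuration undefined) | [Cs+].[O-]C1(Oc2cc(CCCCCCC)c(C(=O)OC(C)(C)C)c(OC)c2)C(C(=O)N(C)OC)c2cc(OCc3ccccc3)cc(OCc3ccccc3)c12 | intermediate (not isolated)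
18 | tert-butyl 4-{[2,4-bis(benzyloxy)-6-{2-[methoxy(methyl)amino]-2-oxoethyl}benzoyl]oxy}-2-heptyl-6-methoxybenzoate | CON(C)C(=O)Cc1cc(OCc2ccccc2)cc(OCc2ccccc2)c1C(=O)Oc1cc(CCCCCCC)c(C(=O)OC(C)(C)C)c(OC)c1 | intermediate
19 | heptylmagnesium bromide | CCCCCCC[Mg]Br | starting material
20 | bromomagnesium alkoxide of the tetrahedral adduct (chelated, racemic, transient) | CCCCCCCC(O[Mg]Br)(Cc1cc(OCc2ccccc2)cc(OCc2ccccc2)c1C(=O)Oc1cc(CCCCCCC)c(C(=O)OC(C)(C)C)c(OC)c1)N(C)OC | intermediate (not isolated)
21 | tert-butyl 4-{[2,4-bis(benzyloxy)-6-(2-oxononyl)benzoyl]oxy}-2-heptyl-6-methoxybenzoate | CCCCCCCC(=O)Cc1cc(OCc2ccccc2)cc(OCc2ccccc2)c1C(=O)Oc1cc(CCCCCCC)c(C(=O)OC(C)(C)C)c(OC)c1 | intermediate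
22 | 4-{[2,4-bis(benzyloxy)-6-(2-oxononyl)benzoyl]oxy}-2-heptyl-6-methoxybenzoic acid | CCCCCCCC(=O)Cc1cc(OCc2ccccc2)cc(OCc2ccccc2)c1C(=O)Oc1cc(CCCCCCC)c(C(=O)O)c(OC)c1 | intermediate
23 | 4-{[2,4-dihydroxy-6-(2-oxononyl)benzoyl]oxy}-2-heptyl-6-methoxybenzoic acid | CCCCCCCC(=O)Cc1cc(O)cc(O)c1C(=O)Oc1cc(CCCCCCC)c(C(=O)O)c(OC)c1 | target

**Total steps:** 11. **Longest linear sequence:** 8 (steps 3, 4, 5, 7, 8, 9, 10, 11).

**Steps most likely to fail**

**Step 8.** Four things may go wrong:
- Ring B phenoxide is lost from the malonamate enolate (ketene pathway) or from the four-membered alkoxide, and the aryne then arylates it irreversibly.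
- The aryl anion is protonated before acyl transfer, giving plain alpha-arylation.
- The ring closes on the amide carbonyl instead of the aryl ester.
- The product enolate is arylated a second time.

The fallback uses only known reaction types. It sets out from 5 (with 12 as coupling partner) and comes back at 18. Aryne 16 released from 5 with KF and 18-crown-6 in THF at rt is inserted into dimethyl malonate, the established symmetrical case, to give methyl 2,4-bis(benzyloxy)-6-(2-methoxy-2-oxoethyl)benzoate F1. KOH in refluxing aqueous ethanol hydrolyses both esters to 2,4-bis(benzyloxy)-6-(carboxymethyl)benzoic acid F2. Ac2O in hot toluene closes 6,8-bis(benzyloxy)isochromane-1,3-dione F3. N,O-dimethylhydroxylamine opens this anhydride at the unconjugated, less hindered carbonyl to give 2,4-bis(benzyloxy)-6-{2-[methoxy(methyl)amino]-2-oxoethyl}benzoic acid F4. Acid F4 is then esterified with phenol 12 through its mixed anhydride with trifluoroacetic anhydride in toluene, the classical coupling for hindered depside acids, to give 18.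

**Step 9.** Three things may go wrong:
- The strongly basic Grignard reagent enolises the benzylic CH2.
- The enolate or the tetrahedral adduct transfers the acyl group onto the neighbouring depside carbonyl, and ring B is lost.
- The reagent attacks the aryl ester directly.

The fallback sets out from 18 and comes back at 23. It replaces the alkyl nucleophile by a slim sp carbanion that is far less basic and adds at −78 °C. Hept-1-ynyllithium (hept-1-yne, n-BuLi, THF) should convert the Weinreb amide into tert-butyl 4-{[2,4-bis(benzyloxy)-6-(2-oxonon-3-yn-1-yl)benzoyl]oxy}-2-heptyl-6-methoxybenzoate F5. Hydrogenation over Pd/C in EtOAc saturates the triple bond and removes both benzyl ethers in one operation, giving tert-butyl 4-{[2,4-dihydroxy-6-(2-oxononyl)benzoyl]oxy}-2-heptyl-6-methoxybenzoate F6. TFA in CH2Cl2 then frees the acid to give 23, with no extra step.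

**Step 6.** Three things may go wrong:
- Salt formation with the acidic Meldrum's acid stalls the ring opening.
- The volatile free amine escapes.
- The malonamic acid decarboxylates on prolonged heating.

The fallback sets out from 12 and 13, comes back at 15, and makes steps 6 and 7 unnecessary by building the two malonyl bonds in the opposite order. Heating phenol 12 with Meldrum's acid 13 in toluene at 90–100 °C, the known phenolysis to aryl hydrogen malonates, should give 3-[4-(tert-butoxycarbonyl)-3-heptyl-5-methoxyphenoxy]-3-oxopropanoic acid F7. Its free acid is then coupled with MeNHOMe·HCl using EDC·HCl and N-methylmorpholine in CH2Cl2 at 0 °C to give 15.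

**Further compounds**
F1 | step 8 | methyl 2,4-bis(benzyloxy)-6-(2-methoxy-2-oxoethyl)benzoate | COC(=O)Cc1cc(OCc2ccccc2)cc(OCc2ccccc2)c1C(=O)OC
F2 | step 8 | 2,4-bis(benzyloxy)-6-(carboxymethyl)benzoic acid | OC(=O)Cc1cc(OCc2ccccc2)cc(OCc2ccccc2)c1C(=O)O
F3 | step 8 | 6,8-bis(benzyloxy)isochromane-1,3-dione | O=C1Cc2cc(OCc3ccccc3)cc(OCc3ccccc3)c2C(=O)O1
F4 | step 8 | 2,4-bis(benzyloxy)-6-{2-[methoxy(methyl)amino]-2-oxoethyl}benzoic acid | CON(C)C(=O)Cc1cc(OCc2ccccc2)cc(OCc2ccccc2)c1C(=O)O
F5 | step 9 | tert-butyl 4-{[2,4-bis(benzyloxy)-6-(2-oxonon-3-yn-1-yl)benzoyl]oxy}-2-heptyl-6-methoxybenzoate | CCCCCC#CC(=O)Cc1cc(OCc2ccccc2)cc(OCc2ccccc2)c1C(=O)Oc1cc(CCCCCCC)c(C(=O)OC(C)(C)C)c(OC)c1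
F6 | step 9 | tert-butyl 4-{[2,4-dihydroxy-6-(2-oxononyl)benzoyl]oxy}-2-heptyl-6-methoxybenzoate | CCCCCCCC(=O)Cc1cc(O)cc(O)c1C(=O)Oc1cc(CCCCCCC)c(C(=O)OC(C)(C)C)c(OC)c1
F7 | step 6 | 3-[4-(tert-butoxycarbonyl)-3-heptyl-5-methoxyphenoxy]-3-oxopropanoic acid | OC(=O)CC(=O)Oc1cc(CCCCCCC)c(C(=O)OC(C)(C)C)c(OC)c1
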